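**Plan**

- Retrosynthesis: the side-chain ketone (C6′) stays masked as a dioxolane until the end. Ring A is cut at C4a–C5 and C8–C8a (retro-[4+2] after formally returning PhSOH and MeOH), which gives 1,3-dimethoxy-1-(trimethylsilyloxy)buta-1,3-diene and a (6R)-3-(phenylsulfinyl)-5,6-dihydropyran-2-one.
- Enabling feature: ring A (C4a, C5, C6, C7, C8, C8a) carries oxygen on C6 (OMe) and on C8 (free OH beside the lactone carbonyl C1) in a 1,3-relationship, the imprint of a 1,1,3-trioxygenated butadiene. Its C4a–C8a edge is the C=C of an unsaturated δ-lactone (ring B).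
- Further cuts: C–S at the lactone α-carbon, the lactone C=C (ring-closing metathesis), the acrylate C–O, the allyl–carbinol C–C, and the chain bond C6′–C7′ (acid chloride plus pentyl Grignard reagent).
- Forward order: side chain, carbinol, ring B by metathesis, sulfur on the α-carbon, ring A by cycloaddition and aromatization, then release of the ketone.
- Stereochemistry: the only stereocentre (C3, R) is set by reagent-controlled asymmetric allylboration of the chain aldehyde and is not touched by any later step.

Key step: step 10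

Assumption: sulfoxide 13 is used as the mixture of sulfur epimers, because sulfur is expelled in step 10; (−)-Ipc2BOMe means the B-methoxydiisopinocampheylborane of the (+)-α-pinene series.

**Route**

Step 1
Reactants: 1 monomethyl pimelate; 2 pentylmagnesium bromide
Product: 4 methyl 7-oxododecanoate, via acid chloride 3 (not isolated)
Conditions: (COCl)2, N,N-dimethylformamide (cat.), CH2Cl2, 0 °C → rt; concentrate; then 2, Fe(acac)3 (3 mol %), THF, −78 °C
Reagents that add atoms: none
Why: Acid chloride formation followed by Fe(acac)3-catalysed acylation of the Grignard reagent (iron-catalysed ketone synthesis), which at −78 °C should be much faster than attack on the methyl ester or on the ketone being formed.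

Step 2
Reactants: 4 methyl 7-oxododecanoate
Product: 5 methyl 6-(2-pentyl-1,3-dioxolan-2-yl)hexanoate
Conditions: ethylene glycol, p-toluenesulfonic acid monohydrate (cat.), toluene, reflux, Dean–Stark trap
Reagents that add atoms: ethylene glycol, OCCO
Why: Acid-catalysed ketalization of the dialkyl ketone driven by azeotropic removal of water, which shields the ketone from hydride, allylborane, sulfenyl chloride and peracid in the steps that follow.

Step 3
Reactants: 5 methyl 6-(2-pentyl-1,3-dioxolan-2-yl)hexanoate
Product: 6 6-(2-pentyl-1,3-dioxolan-2-yl)hexanal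
Conditions: i-Bu2AlH (1.05 equiv), CH2Cl2, −78 °C; MeOH, then aq. KNaC4H4O6 (potassium sodium tartrate)
Reagents that add atoms: none
Why: Partial reduction of the ester with i-Bu2AlH, in which the tetrahedral aluminium hemiacetal should persist at −78 °C until the quench, while the dioxolane is inert to hydride.

Step 4
Reactants: 6 6-(2-pentyl-1,3-dioxolan-2-yl)hexanal
Product: 8 (4R)-9-(2-pentyl-1,3-dioxolan-2-yl)non-1-en-4-ol, via borinate ester 7 (not isolated)
Conditions: (−)-Ipc2BOMe, allylMgBr, Et2O, 0 °C → rt; Mg salts filtered off; 6, Et2O, −100 → −78 °C; then NaOH, H2O2 (aq), rt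
Reagents that add atoms: allylmagnesium bromide, C=CC[Mg]Br
Why: Brown asymmetric allylboration, in which (−)-B-allyldiisopinocampheylborane should deliver the allyl group through a chair-like six-membered transition state to the Si face of the unbranched aldehyde and so set the carbinol centre as R (allyl outranks the alkyl chain), after which alkaline peroxide cleaves the borinate with retention at carbon.

Step 5
Reactants: 8 (4R)-9-(2-pentyl-1,3-dioxolan-2-yl)non-1-en-4-ol
Product: 9 (4R)-9-(2-pentyl-1,3-dioxolan-2-yl)non-1-en-4-yl prop-2-enoate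
Conditions: acryloyl chloride, Et3N, 4-(dimethylamino)pyridine (cat.), CH2Cl2, 0 °C
Reagents that add atoms: acryloyl chloride, C=CC(=O)Cl
Why: Nucleophilic-catalysed O-acylation of the secondary alcohol, which does not involve the bonds of the carbinol carbon and therefore keeps its configuration.

Step 6
Reactants: 9 (4R)-9-(2-pentyl-1,3-dioxolan-2-yl)non-1-en-4-yl prop-2-enoate
Product: 10 (6R)-6-[5-(2-pentyl-1,3-dioxolan-2-yl)pentyl]-5,6-dihydro-2H-pyran-2-one
Conditions: second-generation Grubbs catalyst RuCl2(=CHPh)(PCy3)(H2IMes) (3 mol %), CH2Cl2 (0.01 M), 40 °C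
Reagents that add atoms: none
Why: Ring-closing metathesis, in which the ruthenium carbene should load on the terminal alkene and close onto the acrylate to give the six-membered unsaturated lactone, with loss of ethene as the driving force.

Step 7
Reactants: 10 (6R)-6-[5-(2-pentyl-1,3-dioxolan-2-yl)pentyl]-5,6-dihydro-2H-pyran-2-one
Product: 12 (6R)-6-[5-(2-pentyl-1,3-dioxolan-2-yl)pentyl]-3-(phenylsulfanyl)-5,6-dihydro-2H-pyran-2-one, via chloro sulfide 11 (not isolated)
Conditions: PhSCl, CH2Cl2, −78 °C → rt; then Et3N, 0 °C → rt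
Reagents that add atoms: benzenesulfenyl chloride, ClSc1ccccc1
Why: Sulfenyl chloride addition–dehydrochlorination, the usual way from enones and enoates to their α-phenylsulfanyl derivatives: trans-addition through the thiiranium ion is followed by E1cB loss of HCl from the adduct with sulfur on the α-carbon, and a regioisomeric adduct can equilibrate through the same thiiranium ion.

Step 8
Reactants: 12 (6R)-6-[5-(2-pentyl-1,3-dioxolan-2-yl)pentyl]-3-(phenylsulfanyl)-5,6-dihydro-2H-pyran-2-one
Product: 13 (6R)-6-[5-(2-pentyl-1,3-dioxolan-2-yl)pentyl]-3-(phenylsulfinyl)-5,6-dihydro-2H-pyran-2-one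
Conditions: mCPBA (1.0 equiv), NaHCO3, CH2Cl2, −78 → −30 °C
Reagents that add atoms: mCPBA, O=C(OO)c1cccc(Cl)c1
Why: Peracid oxidation of the sulfide, which at low temperature with one equivalent should stop at the sulfoxide and leave the electron-poor alkene and the buffered ketal alone.

Step 9
Reactants: 14 methyl (E)-3-methoxybut-2-enoate
Product: 15 1,3-dimethoxy-1-(trimethylsilyloxy)buta-1,3-diene
Conditions: LiN(i-Pr)2, THF, −78 °C; Me3SiCl, −78 °C → rt; distillation
Reagents that add atoms: chlorotrimethylsilane, C[Si](C)(C)Cl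
Why: γ-Deprotonation of the β-methoxy enoate and O-silylation of the extended enolate, the standard preparation of this vinylketene acetal.

Step 10
Reactants: 13 (6R)-6-[5-(2-pentyl-1,3-dioxolan-2-yl)pentyl]-3-(phenylsulfinyl)-5,6-dihydro-2H-pyran-2-one; 15 1,3-dimethoxy-1-(trimethylsilyloxy)buta-1,3-diene
Product: 19 (3R)-8-hydroxy-6-methoxy-3-[5-(2-pentyl-1,3-dioxolan-2-yl)pentyl]isochroman-1-one, via cycloadduct 16 (not isolated), via dihydroarene ketal 17 (not isolated), via aryl silyl ether 18 (not isolated)
Conditions: 15 (3 equiv), toluene, 0 °C → rt, then 90 °C; then Bu4NF, AcOH, THF, 0 °C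
Reagents that add atoms: none
Why: Thermal normal-demand Diels–Alder reaction in which the unsubstituted CH2 terminus of the electron-rich vinylketene acetal 15 (largest HOMO coefficient) bonds to the lactone β-carbon (future C4a) and the acetal carbon to the sulfinyl-bearing α-carbon (future C8a), so that C4a–C5 and C8–C8a form together and ring A closes by intermolecular [4+2] annulation onto the lactone. The closest known reaction type is the addition of 1,1,3-trioxygenated butadienes to sulfinyl- or halogen-substituted enones, enoates and quinones used as alkyne equivalents. Suprafacial addition gives the cis-fused adduct 16 with the sulfinyl group and H-4a syn, so heating should bring about sulfoxide syn-elimination to 17, 1,4-loss of methanol from the C8 mixed ketal should aromatize ring A to the silyl ether 18, and buffered fluoride frees the hydrogen-bonded C8 phenol (any 17 that persists collapses to the same phenol once desilylated). The sp3 centres formed at C4a, C8 and C8a are transient and vanish on aromatization, no lasting stereocentre is created, and C3 lies outside the reacting atoms, so facial and endo/exo selectivity do not matter. The selectivity needed is regiochemical and is secured by the substrate: sulfinyl and carbonyl groups on the same carbon make the β-carbon the electrophilic end of the dienophile, which pairs with the nucleophilic diene terminus and places the ketal oxygen on C8 next to C1 and the methoxy group on C6.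

Step 11
Reactants: 19 (3R)-8-hydroxy-6-methoxy-3-[5-(2-pentyl-1,3-dioxolan-2-yl)pentyl]isochroman-1-one
Product: 20 (3R)-8-hydroxy-6-methoxy-3-(6-oxoundecyl)isochroman-1-one
Conditions: 1 M HCl (aq), THF, rt
Reagents that add atoms: water, O
Why: Acid-catalysed hydrolysis of the dioxolane releases the dialkyl ketone, while the lactone, the aryl methyl ether and the non-epimerizable C3 centre should be stable to dilute acid at room temperature.

**Compound list**

1 | monomethyl pimelate (7-methoxy-7-oxoheptanoic acid) | COC(=O)CCCCCC(=O)O | starting material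
2 | pentylmagnesium bromide | CCCCC[Mg]Br | starting material
3 | methyl 7-chloro-7-oxoheptanoate | COC(=O)CCCCCC(=O)Cl | intermediate
4 | methyl 7-oxododecanoate | CCCCCC(=O)CCCCCC(=O)OC | intermediate
5 | methyl 6-(2-pentyl-1,3-dioxolan-2-yl)hexanoate | CCCCCC1(CCCCCC(=O)OC)OCCO1 | intermediate
6 | 6-(2-pentyl-1,3-dioxolan-2-yl)hexanal | CCCCCC1(CCCCCC=O)OCCO1 | intermediate
7 | (4R)-9-(2-pentyl-1,3-dioxolan-2-yl)non-1-en-4-yl diisopinocampheylborinate (Ipc groups of the (+)-α-pinene series) | CCCCCC1(CCCCC[C@@H](OB([C@@H]2C[C@@H]3C[C@H]([C@H]2C)C3(C)C)[C@@H]2C[C@@H]3C[C@H]([C@H]2C)C3(C)C)CC=C)OCCO1 | intermediate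
8 | (4R)-9-(2-pentyl-1,3-dioxolan-2-yl)non-1-en-4-ol | CCCCCC1(CCCCC[C@@H](O)CC=C)OCCO1 | intermediate
9 | (4R)-9-(2-pentyl-1,3-dioxolan-2-yl)non-1-en-4-yl prop-2-enoate | CCCCCC1(CCCCC[C@@H](OC(=O)C=C)CC=C)OCCO1 | intermediate
10 | (6R)-6-[5-(2-pentyl-1,3-dioxolan-2-yl)pentyl]-5,6-dihydro-2H-pyran-2-one | CCCCCC1(CCCCC[C@@H]2CC=CC(=O)O2)OCCO1 | intermediate
11 | (6R)-4-chloro-6-[5-(2-pentyl-1,3-dioxolan-2-yl)pentyl]-3-(phenylsulfanyl)tetrahydro-2H-pyran-2-one (3,4-trans adduct, mixture) | CCCCCC1(CCCCC[C@@H]2CC(Cl)C(Sc3ccccc3)C(=O)O2)OCCO1 | intermediate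
12 | (6R)-6-[5-(2-pentyl-1,3-dioxolan-2-yl)pentyl]-3-(phenylsulfanyl)-5,6-dihydro-2H-pyran-2-one | CCCCCC1(CCCCC[C@@H]2CC=C(Sc3ccccc3)C(=O)O2)OCCO1 | intermediate
13 | (6R)-6-[5-(2-pentyl-1,3-dioxolan-2-yl)pentyl]-3-(phenylsulfinyl)-5,6-dihydro-2H-pyran-2-one (both sulfur epimers) | CCCCCC1(CCCCC[C@@H]2CC=C(S(=O)c3ccccc3)C(=O)O2)OCCO1 | intermediate
14 | methyl (E)-3-methoxybut-2-enoate | CO/C(C)=C/C(=O)OC | starting material
15 | 1,3-dimethoxy-1-(trimethylsilyloxy)buta-1,3-diene | C=C(OC)C=C(OC)O[Si](C)(C)C | intermediate
16 | (3R)-6,8-dimethoxy-3-[5-(2-pentyl-1,3-dioxolan-2-yl)pentyl]-8a-(phenylsulfinyl)-8-(trimethylsilyloxy)-3,4,4a,5,8,8a-hexahydro-1H-isochromen-1-one (cis-fused, mixture of diastereomers) | CCCCCC1(CCCCC[C@@H]2CC3CC(OC)=CC(OC)(O[Si](C)(C)C)C3(S(=O)c4ccccc4)C(=O)O2)OCCO1 | intermediate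
17 | (3R)-6,8-dimethoxy-3-[5-(2-pentyl-1,3-dioxolan-2-yl)pentyl]-8-(trimethylsilyloxy)-3,4,5,8-tetrahydro-1H-isochromen-1-one | CCCCCC1(CCCCC[C@@H]2CC3=C(C(=O)O2)C(OC)(O[Si](C)(C)C)C=C(OC)C3)OCCO1 | intermediate
18 | (3R)-6-methoxy-3-[5-(2-pentyl-1,3-dioxolan-2-yl)pentyl]-8-(trimethylsilyloxy)isochroman-1-one | CCCCCC1(CCCCC[C@@H]2Cc3cc(OC)cc(O[Si](C)(C)C)c3C(=O)O2)OCCO1 | intermediate
19 | (3R)-8-hydroxy-6-methoxy-3-[5-(2-pentyl-1,3-dioxolan-2-yl)pentyl]isochroman-1-one | CCCCCC1(CCCCC[C@@H]2Cc3cc(OC)cc(O)c3C(=O)O2)OCCO1 | intermediate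
20 | (3R)-8-hydroxy-6-methoxy-3-(6-oxoundecyl)isochroman-1-one | CCCCCC(=O)CCCCC[C@@H]1Cc2cc(OC)cc(O)c2C(=O)O1 | target

**Step count**

Total step count: 11. Longest linear sequence: 10 steps (steps 1–8, 10 and 11); step 9 is a one-step side branch.

**Steps most likely to fail**

Step 10. The mixed ketal at C8 may expel trimethylsilanol in place of methanol once the sulfenic acid has gone, so that ring A emerges partly or wholly as the C8 methyl ether. The fallback no longer differentiates the two oxygens in the cycloaddition and places the C8 phenol afterwards by chelation-controlled ether cleavage. It sets out from 13, which is combined with 15 and heated as before. The material that has lost the silanol is (3R)-6,8-dimethoxy-3-[5-(2-pentyl-1,3-dioxolan-2-yl)pentyl]isochroman-1-one F1. Without separation from any 19, this is hydrolysed with 1 M HCl in THF to (3R)-6,8-dimethoxy-3-(6-oxoundecyl)isochroman-1-one F2. BCl3 in CH2Cl2 at −78 → 0 °C should then cleave only the methyl ether peri to the lactone carbonyl, through the six-membered boron chelate, and leave the C6 ether. Any 20 already present passes through unchanged, and the route is rejoined at 20.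

Step 7. Addition of PhSCl to the electron-poor lactone double bond may be sluggish, or the regioisomeric adduct may eliminate toward the β-sulfanyl isomer. The fallback installs a halogen first and makes the C–S bond by cross-coupling. It sets out from 10, which is treated with Br2 in CH2Cl2 at 0 °C to give (6R)-3,4-dibromo-6-[5-(2-pentyl-1,3-dioxolan-2-yl)pentyl]tetrahydro-2H-pyran-2-one F3. Et3N in the same flask removes HBr to give (6R)-3-bromo-6-[5-(2-pentyl-1,3-dioxolan-2-yl)pentyl]-5,6-dihydro-2H-pyran-2-one F4. Coupling of this vinyl bromide with tributyl(phenylsulfanyl)stannane under Pd(PPh3)4 (zerovalent palladium) in toluene at 100 °C should give 12, where the route is rejoined.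

Step 3. The aluminium hemiacetal may collapse before the quench, so that aldehyde is reduced further and mixtures of ester, aldehyde and alcohol result. The fallback separates reduction and oxidation. It sets out from 5, which is reduced fully with LiAlH4 in THF at 0 °C to 6-(2-pentyl-1,3-dioxolan-2-yl)hexan-1-ol F5. Swern oxidation ((COCl)2, DMSO, Et3N, CH2Cl2, −78 °C) then returns the route to 6.

**Further compounds**

F1 | step 10 | (3R)-6,8-dimethoxy-3-[5-(2-pentyl-1,3-dioxolan-2-yl)pentyl]isochroman-1-one | CCCCCC1(CCCCC[C@@H]2Cc3cc(OC)cc(OC)c3C(=O)O2)OCCO1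
F2 | step 10 | (3R)-6,8-dimethoxy-3-(6-oxoundecyl)isochroman-1-one | CCCCCC(=O)CCCCC[C@@H]1Cc2cc(OC)cc(OC)c2C(=O)O1
F3 | step 7 | (6R)-3,4-dibromo-6-[5-(2-pentyl-1,3-dioxolan-2-yl)pentyl]tetrahydro-2H-pyran-2-one | CCCCCC1(CCCCC[C@@H]2CC(Br)C(Br)C(=O)O2)OCCO1
F4 | step 7 | (6R)-3-bromo-6-[5-(2-pentyl-1,3-dioxolan-2-yl)pentyl]-5,6-dihydro-2H-pyran-2-one | CCCCCC1(CCCCC[C@@H]2CC=C(Br)C(=O)O2)OCCO1
F5 | step 3 | 6-(2-pentyl-1,3-dioxolan-2-yl)hexan-1-ol | CCCCCC1(CCCCCCO)OCCO1
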